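**Strategy.** The cycloheptene ring carries a cis-1,5-dioxygenated (Z)-alkene, C4(OH)–C5H=C6(CH3)–C7H2–C8(OAr) (azulene numbering), which is the retron of a double allylboration. The ring is therefore made by a [4+3] annulation of a cyclopentane trans-1,2-dicarbaldehyde (C4 and C8 as formyl groups on C3a and C8a, five-membered ring complete) with a 2-methylpropene carrying boron at C1 and C3. One flask forms C4–C5 by intermolecular allylboration and then C7–C8 by intramolecular allylboration of the α-boryl intermediate; boron-to-oxygen delivery puts both carbinol oxygens on the same ring face. The dialdehyde comes from 3-methylcyclopentenone by asymmetric conjugate addition.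

Key step: step 9

Remark: bicyclic compounds carry azulene numbering (C1 carbinol with isopropyl, C3a methyl-bearing fusion carbon, C4 allylic carbinol, C5=C6, C7, C8 ester carbinol, C8a); the ligand and catalyst antipodes are assumed to be those that give the drawn configurations.

**Step 1**
Reactants: 1 3-methylcyclopent-2-en-1-one; 2 hex-1-yne
Product: 5 trimethyl({(3R)-3-[(1E)-hex-1-en-1-yl]-3-methylcyclopent-1-en-1-yl}oxy)silane, via alkenylalane 3 (not isolated), via aluminium enolate 4 (not isolated)
Conditions: 2, iBu2AlH, hexane, 50 °C; then 1, Cu(OTf)2 (5 mol%), chiral sulfonate-bearing imidazolinium salt (NHC precursor, 5 mol%), THF, −30 °C; then TMSOTf, −30 to 0 °C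
Reagents that add atoms: trimethylsilyl triflate, C[Si](C)(C)OS(=O)(=O)C(F)(F)F
Why: Copper-catalysed asymmetric conjugate addition of an alkenylalane (from hydroalumination of 2) to a β-methyl cyclic enone is an established route to all-carbon quaternary centres; the ligand antipode fixes the methyl-bearing stereocentre (3R in 5, the later C3a), and the silyl triflate traps the aluminium enolate regiospecifically on the hindered side.

**Step 2**
Reactants: 5 silyl enol ether
Product: 6 (3R)-2-(dimethoxymethyl)-3-[(1E)-hex-1-en-1-yl]-3-methylcyclopentan-1-one (C2 epimers)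
Conditions: HC(OMe)3, TMSOTf (5 mol%), CH2Cl2, −78 °C
Reagents that add atoms: trimethyl orthoformate, COC(OC)OC
Why: Mukaiyama-type alkylation of the enol silane by the dimethoxycarbenium ion places the masked formyl group at C2 only; the configuration at C2 is left open because step 3 equilibrates it.

**Step 3**
Reactants: 6 keto acetal
Product: 9 (2S,3S)-2,3-bis(dimethoxymethyl)-3-methylcyclopentan-1-one, via keto aldehyde 7 (not isolated), via epimeric bis-acetal ketone 8 (not isolated)
Conditions: O3, CH2Cl2/MeOH, −78 °C; Me2S; then HC(OMe)3, CeCl3·7H2O (10 mol%), MeOH, rt; then K2CO3, MeOH, rt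
Reagents that add atoms: trimethyl orthoformate, COC(OC)OC
Why: Ozonolysis cleaves the disubstituted alkene to the neopentyl aldehyde, lanthanide-catalysed acetalisation is selective for aldehyde over ketone, and base-mediated epimerisation through the enolate should put the C2 acetal trans to the bulkier C3 acetal (cis to methyl), so C2 (the later C8a) is set by thermodynamic control.

**Step 4**
Reactants: 9 bis-acetal ketone
Product: 10 (1R,2R,3S)-2,3-bis(dimethoxymethyl)-3-methyl-1-(propan-2-yl)cyclopentan-1-ol
Conditions: iPrMgCl, CeCl3, THF, −78 to 0 °C; aq. NH4Cl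
Reagents that add atoms: isopropylmagnesium chloride, CC(C)[Mg]Cl
Why: Organocerium 1,2-addition suppresses enolisation and reduction, and the nucleophile should approach anti to the adjacent C2 dimethoxymethyl group (the face of C2–H), which gives the tertiary alcohol with OH cis to that group (1R).

**Step 5**
Reactants: 10 tertiary alcohol
Product: 12 (1S,2R,3R)-1-methyl-3-(propan-2-yl)-3-[(triethylsilyl)oxy]cyclopentane-1,2-dicarbaldehyde, via bis-collidinium salt 11 (not isolated)
Conditions: TESOTf (6 equiv), 2,4,6-collidine (9 equiv), CH2Cl2, 0 °C to rt; then H2O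
Reagents that add atoms: triethylsilyl triflate, CC[Si](CC)(CC)OS(=O)(=O)C(F)(F)F; water, O
Why: The silyl triflate silylates the tertiary alcohol and, with the hindered pyridine, turns both dimethyl acetals into collidinium N,O-acetals that water hydrolyses to the aldehydes without acid (acetal cleavage by silyl triflate and pyridine base), so the β-silyloxy aldehyde should neither eliminate nor epimerise.

**Step 6**
Reactants: 13 prop-2-yn-1-ol
Product: 15 (2E)-3-iodo-2-methylprop-2-en-1-ol, via alkenylalane alkoxide 14 (not isolated)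
Conditions: Me3Al (3 equiv), Cp2ZrCl2 (25 mol%), CH2Cl2, 0 °C to rt; then I2, THF, −30 °C
Reagents that add atoms: trimethylaluminium, C[Al](C)C; iodine, II
Why: Negishi zirconium-catalysed carboalumination adds methyl and aluminium syn across the alkyne and iodinolysis proceeds with retention, giving the E-iodide only.

**Step 7**
Reactants: 15 iodo alcohol
Product: 16 (2E)-2-methyl-3-(4,4,5,5-tetramethyl-1,3,2-dioxaborolan-2-yl)prop-2-en-1-ol
Conditions: B2pin2, PdCl2(PPh3)2 (3 mol%), PPh3, KOPh, toluene, 50 °C
Reagents that add atoms: bis(pinacolato)diboron, CC1(C)OB(OC1(C)C)B2OC(C)(C)C(C)(C)O2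
Why: Miyaura borylation of the alkenyl iodide proceeds with retention of the double-bond geometry and tolerates the free alcohol.

**Step 8**
Reactants: 16 boryl allylic alcohol
Product: 17 2,2'-[(1E)-2-methylprop-1-ene-1,3-diyl]bis(4,4,5,5-tetramethyl-1,3,2-dioxaborolane)
Conditions: B2pin2, Pd(MeCN)4(BF4)2 (5 mol%), DMSO/MeOH, rt
Reagents that add atoms: bis(pinacolato)diboron, CC1(C)OB(OC1(C)C)B2OC(C)(C)C(C)(C)O2
Why: Palladium-catalysed borylation of the allylic alcohol through a π-allyl intermediate delivers boron to the unsubstituted terminus and should keep the E-alkenylboronate.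

**Step 9**
Reactants: 12 dialdehyde; 17 bis-boronate (1.05 equiv)
Product: 20 (1R,3aS,4R,8S,8aS)-3a,6-dimethyl-1-(propan-2-yl)-1-[(triethylsilyl)oxy]-1,2,3,3a,4,7,8,8a-octahydroazulene-4,8-diol, via mono-allylboration adduct 18 (not isolated), via bis-borate 19 (not isolated)
Conditions: (R)-TRIP (10 mol%), 4 Å MS, toluene (0.02 M), 0 °C to rt, then 60 °C; aq. NaHCO3/MeOH work-up
Reagents that add atoms: none
Why: Proposed new method: a one-pot double allylboration run as a [4+3] annulation, in which the allyl–B(pin) terminus of 17 adds through a chair six-membered transition state to the less encumbered, non-enolisable C1-formyl group of 12 (C4–C5 bond, anti adduct 18 from the E-reagent), and the α-boryl methallyl unit so generated then allylborates the remaining formyl group intramolecularly (C7–C8 bond) with transfer of boron from C5 to the C8 oxygen. The closest known reaction type is the one-pot double allylboration of two aldehydes with γ-boryl allylboron reagents, which gives 1,5-diols; the ring-closing second stage on a 1,4-dialdehyde, which has to pass through a boat-like bicyclo[3.2.2] transition state, is the untested part. The seven-membered ring closes by intramolecular SE2' attack of the allyl terminus C7 on the aldehyde carbon C8, and the ring forces the new C5=C6 bond to be Z. C4 is set by the phosphoric acid catalyst (Re-face addition, expected to override the weak intrinsic bias of the α-quaternary aldehyde) and C8 by suprafacial boron-to-oxygen delivery from C5, which places both oxygens on the same face. The step needs site selectivity between the two formyl groups, which the cis-flanking methyl and triethylsilyloxy groups around the C2-formyl group should secure, and it needs the trans ring fusion, which is already fixed in 12.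

**Step 10**
Reactants: 20 silyl ether diol
Product: 21 (1R,3aS,4R,8S,8aS)-3a,6-dimethyl-1-(propan-2-yl)-1,2,3,3a,4,7,8,8a-octahydroazulene-1,4,8-triol
Conditions: HF·pyridine, THF/pyridine, 0 °C to rt
Reagents that add atoms: none
Why: Fluoride cleaves the Si–O bond of the tertiary triethylsilyl ether without touching the allylic alcohol, and removal of this group frees the space around the C8 hydroxyl for the last step.

**Step 11**
Reactants: 21 triol; 22 4-methoxybenzoyl chloride (1.05 equiv)
Product: 23 (1R,3aS,4R,8S,8aS)-1,4-dihydroxy-3a,6-dimethyl-1-(propan-2-yl)-1,2,3,3a,4,7,8,8a-octahydroazulen-8-yl 4-methoxybenzoate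
Conditions: pyridine, DMAP (10 mol%), CH2Cl2, 0 °C
Reagents that add atoms: none
Why: DMAP-catalysed acylation should take place at the C8 hydroxyl, which is flanked by CH2 and CH, in preference to the neopentyl allylic C4 hydroxyl next to the quaternary C3a and to the tertiary C1 hydroxyl.

**Compound list**
1 | 3-methylcyclopent-2-en-1-one | CC1=CC(=O)CC1 | starting material
2 | hex-1-yne | CCCCC#C | starting material
3 | [(1E)-hex-1-en-1-yl]bis(2-methylpropyl)alumane | CCCC/C=C/[Al](CC(C)C)CC(C)C | intermediate
4 | bis(2-methylpropyl)aluminium (3R)-3-[(1E)-hex-1-en-1-yl]-3-methylcyclopent-1-en-1-olate | CCCC/C=C/[C@@]1(C)CCC(O[Al](CC(C)C)CC(C)C)=C1 | intermediate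
5 | trimethyl({(3R)-3-[(1E)-hex-1-en-1-yl]-3-methylcyclopent-1-en-1-yl}oxy)silane | CCCC/C=C/[C@@]1(C)CCC(O[Si](C)(C)C)=C1 | intermediate
6 | (3R)-2-(dimethoxymethyl)-3-[(1E)-hex-1-en-1-yl]-3-methylcyclopentan-1-one (C2 epimers) | CCCC/C=C/[C@@]1(C)CCC(=O)C1C(OC)OC | intermediate
7 | (1S)-2-(dimethoxymethyl)-1-methyl-3-oxocyclopentane-1-carbaldehyde (C2 epimers) | O=C[C@@]1(C)CCC(=O)C1C(OC)OC | intermediate
8 | (3S)-2,3-bis(dimethoxymethyl)-3-methylcyclopentan-1-one (C2 epimers) | COC(OC)[C@@]1(C)CCC(=O)C1C(OC)OC | intermediate
9 | (2S,3S)-2,3-bis(dimethoxymethyl)-3-methylcyclopentan-1-one (acetal groups trans) | COC(OC)[C@@]1(C)CCC(=O)[C@@H]1C(OC)OC | intermediate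
10 | (1R,2R,3S)-2,3-bis(dimethoxymethyl)-3-methyl-1-(propan-2-yl)cyclopentan-1-ol | COC(OC)[C@@]1(C)CC[C@@](O)(C(C)C)[C@@H]1C(OC)OC | intermediate
11 | triethylsilyl ether of 10 in which each acetal has become CH(OMe)(2,4,6-trimethylpyridinium-1-yl), ditriflate | COC([n+]1c(C)cc(C)cc1C)[C@@]2(C)CC[C@@](O[Si](CC)(CC)CC)(C(C)C)[C@@H]2C(OC)[n+]3c(C)cc(C)cc3C.[O-]S(=O)(=O)C(F)(F)F.[O-]S(=O)(=O)C(F)(F)F | intermediate
12 | (1S,2R,3R)-1-methyl-3-(propan-2-yl)-3-[(triethylsilyl)oxy]cyclopentane-1,2-dicarbaldehyde | O=C[C@@]1(C)CC[C@@](O[Si](CC)(CC)CC)(C(C)C)[C@@H]1C=O | intermediate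
13 | prop-2-yn-1-ol | C#CCO | starting material
14 | dimethylaluminium (2E)-3-(dimethylalumanyl)-2-methylprop-2-en-1-olate | C[Al](C)OC/C(C)=C/[Al](C)C | intermediate
15 | (2E)-3-iodo-2-methylprop-2-en-1-ol | OC/C(C)=C/I | intermediate
16 | (2E)-2-methyl-3-(4,4,5,5-tetramethyl-1,3,2-dioxaborolan-2-yl)prop-2-en-1-ol | OC/C(C)=C/B1OC(C)(C)C(C)(C)O1 | intermediate
17 | 2,2'-[(1E)-2-methylprop-1-ene-1,3-diyl]bis(4,4,5,5-tetramethyl-1,3,2-dioxaborolane) | B1(OC(C)(C)C(C)(C)O1)C/C(C)=C/B2OC(C)(C)C(C)(C)O2 | intermediate
18 | 12 in which the C1-formyl group has become (1R,2R)-CH(OBpin)–CH(Bpin)–C(CH3)=CH2, C2-formyl intact | C=C(C)[C@@H](B1OC(C)(C)C(C)(C)O1)[C@@H](OB2OC(C)(C)C(C)(C)O2)[C@@]3(C)CC[C@@](O[Si](CC)(CC)CC)(C(C)C)[C@@H]3C=O | intermediate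
19 | 4,8-bis(pinacol borate) of 20 | CC1(C)OB(O[C@H]2CC(C)=C[C@@H](OB3OC(C)(C)C(C)(C)O3)[C@@]4(C)CC[C@@](O[Si](CC)(CC)CC)(C(C)C)[C@H]24)OC1(C)C | intermediate
20 | (1R,3aS,4R,8S,8aS)-3a,6-dimethyl-1-(propan-2-yl)-1-[(triethylsilyl)oxy]-1,2,3,3a,4,7,8,8a-octahydroazulene-4,8-diol | O[C@H]1CC(C)=C[C@@H](O)[C@@]2(C)CC[C@@](O[Si](CC)(CC)CC)(C(C)C)[C@H]12 | intermediate
21 | (1R,3aS,4R,8S,8aS)-3a,6-dimethyl-1-(propan-2-yl)-1,2,3,3a,4,7,8,8a-octahydroazulene-1,4,8-triol | O[C@H]1CC(C)=C[C@@H](O)[C@@]2(C)CC[C@@](O)(C(C)C)[C@H]12 | intermediate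
22 | 4-methoxybenzoyl chloride | COc1ccc(cc1)C(Cl)=O | starting material
23 | (1R,3aS,4R,8S,8aS)-1,4-dihydroxy-3a,6-dimethyl-1-(propan-2-yl)-1,2,3,3a,4,7,8,8a-octahydroazulen-8-yl 4-methoxybenzoate | COc1ccc(C(=O)O[C@H]2CC(C)=C[C@@H](O)[C@@]3(C)CC[C@@](O)(C(C)C)[C@H]23)cc1 | target

Total step count: 11. Longest linear sequence: 8 steps (steps 1–5 and 9–11); steps 6–8 make the three-carbon partner.

**Steps most likely to fail**

Step 9 (proposed new method). The ring-closing second allylboration has to pass a strained boat-like transition state and may be outrun by β-oxygen elimination of the α-boryl borate or by intermolecular reaction. Site selectivity between the two formyl groups and catalyst control at C4 may also fall short. The fallback sets out from 12 and returns at 20, making the two bonds separately by known reactions. An amino-alcohol-controlled alkenylzinc (vinyl) addition to the more accessible C1-formyl group, with silylation in the same flask (TMSCl), should give the silylated allylic alcohol F1. Brown methallylation of the remaining aldehyde with B-methallyldiisopinocampheylborane should give the diene F2. Ring-closing metathesis with second-generation Grubbs catalyst should give the ring-closed silyl ether F3, and K2CO3/MeOH removes the trimethylsilyl group to give 20.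

Step 4. The branched Grignard reagent may enolise or reduce the hindered ketone, and facial discrimination may be incomplete. The fallback sets out from 9 and returns at 10. Addition of 2-propenylmagnesium bromide with CeCl3, an sp2 nucleophile without β-hydrogens, should give the tertiary allylic alcohol F4. Hydrogenation of the isopropenyl group (H2, PtO2, EtOAc) then gives 10.

Step 11. Acylation may not discriminate well enough between the two secondary hydroxyl groups, giving the C4 ester or the diester. The fallback sets out from 21 and returns at 23 by delivering the acyl group through the tertiary hydroxyl. Trimethyl 4-methoxyorthobenzoate with catalytic camphorsulfonic acid should tie the C1 and C8 oxygens into the six-membered cyclic orthoester F5. Mild hydrolysis (aq. AcOH) should open F5 to the ester of the secondary C8 oxygen, 23.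

**Further compounds**
F1 | step 9 | 12 with the C1-formyl group converted into (R)-CH(OSiMe3)–CH=CH2 | C[Si](C)(C)O[C@H](C=C)[C@@]1(C)CC[C@@](O[Si](CC)(CC)CC)(C(C)C)[C@@H]1C=O
F2 | step 9 | F1 with the C2-formyl group converted into (S)-CH(OH)–CH2–C(CH3)=CH2 | C[Si](C)(C)O[C@H](C=C)[C@@]1(C)CC[C@@](O[Si](CC)(CC)CC)(C(C)C)[C@@H]1[C@@H](O)CC(C)=C
F3 | step 9 | C4 trimethylsilyl ether of 20 | O[C@H]1CC(C)=C[C@@H](O[Si](C)(C)C)[C@@]2(C)CC[C@@](O[Si](CC)(CC)CC)(C(C)C)[C@H]12
F4 | step 4 | (1S,2R,3S)-2,3-bis(dimethoxymethyl)-3-methyl-1-(prop-1-en-2-yl)cyclopentan-1-ol | COC(OC)[C@@]1(C)CC[C@@](O)(C(C)=C)[C@@H]1C(OC)OC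
F5 | step 11 | cyclic methyl 4-methoxyorthobenzoate bridging O1 and O8 of 21, C4 hydroxyl free | COc1ccc(cc1)C2(OC)O[C@H]3CC(C)=C[C@@H](O)[C@@]4(C)CC[C@@](O2)(C(C)C)[C@H]34
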